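## Plan

- **Retrosynthetic cuts, in order:** the C3'–OH bond (epoxide opened by water), the O7–C1' ether bond, the O7–CH3 bond (unmasking of the C7 phenol), the C3=C4 and O1–C2 bonds of the pyranone, the C4a–C8a bond of the benzene ring, and the C5–C6 bond (vinyllithium added to a squarate ester).
- **Enabling feature:** the benzene ring carries oxygen on four neighbouring carbons (C6, C7, C8, C8a), followed by C5–H and the carbon-substituted C4a. C6–C8a with their oxygens are the four carbons of dimethyl squarate; C5, C4a and C4 are a three-carbon alkenyl acetal.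
- **Forward order:** the benzene ring is made first (cyclobutenone opening, then 6π closure), the pyranone ring second, then O7 is freed and the C10 chain is attached and hydrolysed.
- **Stereochemistry:** both centres come from the Sharpless epoxidation of nerol with D-(−)-diethyl tartrate, which should give the (2R,3S)-epoxide. C2' is carried through unchanged and C3' is inverted when water opens the epoxide, giving (2'R,3'R).

Key step: step 3

Assumption: nerol is taken as the pure Z isomer and stannane 2 as the E isomer after distillation; a Z contaminant in 2 would converge on the same arene, whereas geraniol in 14 would end as a diastereomer of the target.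

## Route

Step 1
Reactants: 1 3,3-diethoxyprop-1-yne
Product: 2 (E)-tributyl(3,3-diethoxyprop-1-en-1-yl)stannane
Conditions: Bu3SnH, AIBN (cat.), neat, 85 °C
Reagents that add atoms: tributylstannane, CCCC[SnH](CCCC)CCCC
Why: Radical chain hydrostannylation of a terminal alkyne puts tin on the terminal carbon, and reversible addition of the stannyl radical under these conditions should favour the (E)-vinylstannane.

Step 2
Reactants: 2 (E)-tributyl(3,3-diethoxyprop-1-en-1-yl)stannane; 3 dimethyl squarate
Product: 6 4-[(E)-3,3-diethoxyprop-1-enyl]-2,3,4-trimethoxycyclobut-2-en-1-one (racemic), via (E)-3,3-diethoxyprop-1-enyllithium 4 (not isolated), via lithium cyclobutenolate 5 (not isolated)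
Conditions: n-BuLi, THF, −78 °C; then 3, −78 °C; then MeOTf, −78 → 0 °C
Reagents that add atoms: methyl trifluoromethanesulfonate, COS(=O)(=O)C(F)(F)F
Why: Tin–lithium exchange gives the vinyllithium with retention of geometry, its 1,2-addition to one of the two equivalent carbonyl groups is the normal course for squarate esters, and the tertiary lithium alkoxide should be trapped on oxygen by the hard electrophile MeOTf (Williamson-type O-methylation) before it can fragment.

Step 3
Reactants: 6 4-[(E)-3,3-diethoxyprop-1-enyl]-2,3,4-trimethoxycyclobut-2-en-1-one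
Product: 9 2-(diethoxymethyl)-4,5,6-trimethoxyphenol, via dienylketene 7 (not isolated), via cyclohexadienone 8 (not isolated)
Conditions: PhMe (degassed), 110 °C
Reagents that add atoms: none
Why: Heat opens the four-membered ring of 6 by conrotatory 4π electrocyclic cleavage of the C1–C4 bond to the dienylketene 7, whose ketene carbon (future C8a, its oxygen the future O1) and acetal-bearing alkene terminus (future C4a) join in a thermal disrotatory 6π electrocyclisation to dienone 8, and enolisation delivers phenol 9. The closest known reaction type is the Moore rearrangement of 4-alkenyl-4-alkoxycyclobutenones made from squarate esters. The benzene ring is closed in this 6π electrocyclic mode through the single new C4a–C8a bond, all six ring atoms coming from the open-chain trienone. No stereocentre is created, the racemic quaternary centre of 6 becoming the trigonal C6 and the sp3 carbon of 8 being lost on tautomerisation. The only selectivity needed is torquoselectivity, and the C4 methoxy group, a donor, should rotate outward so that the alkenyl group lies cis to the ketene, while the twofold symmetry of the squarate unit leaves no regiochemical choice and the alkene geometry is erased on aromatisation. The neutral aprotic medium should leave the diethyl acetal and the three methyl ethers untouched.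

Step 4
Reactants: 9 2-(diethoxymethyl)-4,5,6-trimethoxyphenol
Product: 10 2-hydroxy-3,4,5-trimethoxybenzaldehyde
Conditions: 1 M HCl, THF, rt
Reagents that add atoms: water, O
Why: Acid-catalysed hydrolysis of the acyclic diethyl acetal is fast under conditions that leave aryl methyl ethers alone, and the product is stabilised by the hydrogen bond between the phenol and the new formyl group.

Step 5
Reactants: 10 2-hydroxy-3,4,5-trimethoxybenzaldehyde
Product: 12 6,7,8-trimethoxy-2H-chromen-2-one, via acyl ylide 11 (not isolated)
Conditions: Ph3P=C=C=O, PhMe, 110 °C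
Reagents that add atoms: (triphenylphosphoranylidene)ketene, O=C=C=P(c1ccccc1)(c1ccccc1)c1ccccc1
Why: The phenol adds to the ketene unit of Ph3P=C=C=O to give the stabilised acyl ylide 11, and its intramolecular Wittig reaction with the ortho formyl group can only form the cis C3=C4 bond inside the new pyranone ring (coumarin synthesis with the Bestmann ylide).

Step 6
Reactants: 12 6,7,8-trimethoxy-2H-chromen-2-one
Product: 13 7-hydroxy-6,8-dimethoxy-2H-chromen-2-one (isofraxidin)
Conditions: AlCl3, CH2Cl2, 0 °C → rt; then ice-water
Reagents that add atoms: none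
Why: Lewis-acid ether cleavage by AlCl3 should pick the C7 methyl ether, whose oxygen is pushed out of the ring plane by its two ortho methoxy neighbours and whose aryloxide is conjugated through C4a with the lactone carbonyl, in the way the central ether of 3,4,5-trimethoxyaryl carbonyl compounds is cleaved selectively.

Step 7
Reactants: 14 nerol
Product: 15 [(2R,3S)-3-methyl-3-(4-methylpent-3-en-1-yl)oxiran-2-yl]methanol ((2R,3S)-2,3-epoxynerol)
Conditions: Ti(OiPr)4 (cat.), D-(−)-diethyl tartrate (cat.), t-BuOOH, 4 Å molecular sieves, CH2Cl2, −20 °C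
Reagents that add atoms: tert-butyl hydroperoxide, CC(C)(C)OO
Why: In the Sharpless asymmetric epoxidation the titanium tartrate complex binds the allylic hydroxyl and delivers oxygen to one face of the C2=C3 bond only, the D-(−)-tartrate setting both new centres as (2R,3S) on this Z-allylic alcohol and leaving the isolated C6=C7 alkene alone.

Step 8
Reactants: 13 7-hydroxy-6,8-dimethoxy-2H-chromen-2-one; 15 (2R,3S)-2,3-epoxynerol
Product: 16 6,8-dimethoxy-7-{[(2R,3S)-3-methyl-3-(4-methylpent-3-en-1-yl)oxiran-2-yl]methoxy}-2H-chromen-2-one
Conditions: PPh3, DIAD, THF, 0 °C → rt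
Reagents that add atoms: none
Why: The Mitsunobu reaction activates the primary hydroxyl of 15 for SN2 displacement by the acidic phenol 13, so the ether forms at C1' and neither epoxide stereocentre is touched.

Step 9
Reactants: 16 6,8-dimethoxy-7-{[(2R,3S)-3-methyl-3-(4-methylpent-3-en-1-yl)oxiran-2-yl]methoxy}-2H-chromen-2-one
Product: 17 7-{[(2R,3R)-2,3-dihydroxy-3,7-dimethyloct-6-en-1-yl]oxy}-6,8-dimethoxy-2H-chromen-2-one
Conditions: HClO4 (cat.), THF/H2O, 0 °C
Reagents that add atoms: water, O
Why: In this acid-catalysed epoxide hydrolysis water should attack the protonated epoxide at the tertiary C3' from the side opposite the leaving oxygen (anti opening with inversion) while C2' keeps its oxygen and configuration, so the (2R,3S)-epoxide gives the (2'R,3'R)-diol, and cold dilute acid should spare the lactone and the trisubstituted alkene.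

## Compound list

1 | 3,3-diethoxyprop-1-yne | C#CC(OCC)OCC | starting material
2 | (E)-tributyl(3,3-diethoxyprop-1-en-1-yl)stannane | CCCC[Sn](CCCC)(CCCC)/C=C/C(OCC)OCC | intermediate
3 | dimethyl squarate (3,4-dimethoxycyclobut-3-ene-1,2-dione) | COC1=C(OC)C(=O)C1=O | starting material
4 | (E)-3,3-diethoxyprop-1-enyllithium | [Li]/C=C/C(OCC)OCC | intermediate
5 | lithium 1-[(E)-3,3-diethoxyprop-1-enyl]-2,3-dimethoxy-4-oxocyclobut-2-en-1-olate (racemic) | [Li+].[O-]C1(/C=C/C(OCC)OCC)C(OC)=C(OC)C1=O | intermediate
6 | 4-[(E)-3,3-diethoxyprop-1-enyl]-2,3,4-trimethoxycyclobut-2-en-1-one (racemic) | O=C1C(OC)=C(OC)C1(OC)/C=C/C(OCC)OCC | intermediate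
7 | (3Z,5E)-7,7-diethoxy-2,3,4-trimethoxyhepta-1,3,5-trien-1-one | O=C=C(OC)/C(OC)=C(OC)\C=C\C(OCC)OCC | intermediate
8 | 6-(diethoxymethyl)-2,3,4-trimethoxycyclohexa-2,4-dien-1-one (racemic) | O=C1C(OC)=C(OC)C(OC)=CC1C(OCC)OCC | intermediate
9 | 2-(diethoxymethyl)-4,5,6-trimethoxyphenol | CCOC(OCC)c1cc(OC)c(OC)c(OC)c1O | intermediate
10 | 2-hydroxy-3,4,5-trimethoxybenzaldehyde | O=Cc1cc(OC)c(OC)c(OC)c1O | intermediate
11 | 2-formyl-4,5,6-trimethoxyphenyl (triphenylphosphoranylidene)acetate | O=Cc1cc(OC)c(OC)c(OC)c1OC(=O)C=P(c2ccccc2)(c3ccccc3)c4ccccc4 | intermediate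
12 | 6,7,8-trimethoxy-2H-chromen-2-one | COc1cc2ccc(=O)oc2c(OC)c1OC | intermediate
13 | 7-hydroxy-6,8-dimethoxy-2H-chromen-2-one (isofraxidin) | COc1cc2ccc(=O)oc2c(OC)c1O | intermediate
14 | nerol ((Z)-3,7-dimethylocta-2,6-dien-1-ol) | OC/C=C(C)\CCC=C(C)C | starting material
15 | [(2R,3S)-3-methyl-3-(4-methylpent-3-en-1-yl)oxiran-2-yl]methanol | OC[C@H]1O[C@@]1(C)CCC=C(C)C | intermediate
16 | 6,8-dimethoxy-7-{[(2R,3S)-3-methyl-3-(4-methylpent-3-en-1-yl)oxiran-2-yl]methoxy}-2H-chromen-2-one | COc1cc2ccc(=O)oc2c(OC)c1OC[C@H]1O[C@@]1(C)CCC=C(C)C | intermediate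
17 | 7-{[(2R,3R)-2,3-dihydroxy-3,7-dimethyloct-6-en-1-yl]oxy}-6,8-dimethoxy-2H-chromen-2-one | COc1cc2ccc(=O)oc2c(OC)c1OC[C@@H](O)[C@](C)(O)CCC=C(C)C | target

## Step count and risks

Total steps: 9. Longest linear sequence: 8 steps (steps 1–6, 8 and 9, from 3,3-diethoxyprop-1-yne 1); step 7 is the only step of the side branch.

**Step 9 (epoxide hydrolysis).** The protonated epoxide may ionise at C3' before water arrives, so that configuration at C3' leaks. Water may also attack C2', which would give the enantiomer, and a hydride shift to a ketone or hydration of the distal alkene may compete. The fallback sets out from nerol 14, takes isofraxidin 13 from step 6, and comes back to the route at target 17. Epoxidation of 14 as in step 7, but with L-(+)-diethyl tartrate, would give [(2S,3R)-3-methyl-3-(4-methylpent-3-en-1-yl)oxiran-2-yl]methanol F1. Warming F1 with aqueous NaOH in t-BuOH would bring about the Payne rearrangement: the C1 alkoxide attacks C2 with inversion to give the terminal epoxide (2R)-6-methyl-2-[(2R)-oxiran-2-yl]hept-5-en-2-ol F2, which hydroxide opens at its CH2 group to (2R,3R)-3,7-dimethyloct-6-ene-1,2,3-triol F3. Both centres are then fixed by SN2 events and C3 is never ionised. Selective sulfonylation of the primary hydroxyl (TsCl, Et3N, Bu2SnO cat., CH2Cl2) would give (2R,3R)-2,3-dihydroxy-3,7-dimethyloct-6-en-1-yl 4-methylbenzenesulfonate F4. Heating F4 with 13 and K2CO3 in DMF would close it back to F2 and let the aryloxide open that epoxide at the terminal carbon, giving 17 without an acid step.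

**Step 6 (ether cleavage at C7).** AlCl3 may also cleave the C6 or C8 ether (loss of site selectivity or over-cleavage), or be held back by the lactone carbonyl. The fallback sets out from 12 and comes back at 13, and it reverses the polarity of the cleavage: NaSEt in DMF at about 110 °C, then acidification. The methyl group is then removed by SN2 attack, so the ether that goes is the one whose aryloxide is the best leaving group. That is O7, which is conjugated through C4a and C4=C3 with the lactone carbonyl, whereas the Lewis-acid method selects by basicity and crowding of the ether oxygen. A lactone opened by thiolate should close again on acidification. This detour passes through no compound outside the list (F0).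

**Step 2 (addition and in-flask O-methylation).** Methylation of the hindered tertiary lithium alkoxide may lag behind its fragmentation on warming, and excess MeOTf may alkylate the acetal oxygens. The fallback sets out from 2 and 3 and comes back at aldehyde 10; the tertiary oxygen is carried free through the ring construction and methylated afterwards. Vinyllithium 4 (from 2 and n-BuLi) would be added to 3 at −78 °C and quenched cold with aqueous NH4Cl to give 4-[(E)-3,3-diethoxyprop-1-enyl]-4-hydroxy-2,3-dimethoxycyclobut-2-en-1-one F5. Heating F5 in toluene under argon would open it to (3Z,5E)-7,7-diethoxy-4-hydroxy-2,3-dimethoxyhepta-1,3,5-trien-1-one F6, which closes to 6-(diethoxymethyl)-4-hydroxy-2,3-dimethoxycyclohexa-2,4-dien-1-one F7 and tautomerises to 2-(diethoxymethyl)-5,6-dimethoxybenzene-1,4-diol F8. Dilute aqueous HCl in THF would give 2,5-dihydroxy-3,4-dimethoxybenzaldehyde F9. MeI (one equivalent) with K2CO3 in acetone should then methylate only the C5 hydroxyl, because the C2 hydroxyl is tied up in a hydrogen bond to the formyl group, and this gives 10.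

## Further compounds

F1 | step 9 | [(2S,3R)-3-methyl-3-(4-methylpent-3-en-1-yl)oxiran-2-yl]methanol | OC[C@@H]1O[C@]1(C)CCC=C(C)C
F2 | step 9 | (2R)-6-methyl-2-[(2R)-oxiran-2-yl]hept-5-en-2-ol | C1[C@@H](O1)[C@](C)(O)CCC=C(C)C
F3 | step 9 | (2R,3R)-3,7-dimethyloct-6-ene-1,2,3-triol | OC[C@@H](O)[C@](C)(O)CCC=C(C)C
F4 | step 9 | (2R,3R)-2,3-dihydroxy-3,7-dimethyloct-6-en-1-yl 4-methylbenzenesulfonate | Cc1ccc(cc1)S(=O)(=O)OC[C@@H](O)[C@](C)(O)CCC=C(C)C
F0 | step 6 | none | none
F5 | step 2 | 4-[(E)-3,3-diethoxyprop-1-enyl]-4-hydroxy-2,3-dimethoxycyclobut-2-en-1-one (racemic) | O=C1C(OC)=C(OC)C1(O)/C=C/C(OCC)OCC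
F6 | step 2 | (3Z,5E)-7,7-diethoxy-4-hydroxy-2,3-dimethoxyhepta-1,3,5-trien-1-one | O=C=C(OC)/C(OC)=C(O)\C=C\C(OCC)OCC
F7 | step 2 | 6-(diethoxymethyl)-4-hydroxy-2,3-dimethoxycyclohexa-2,4-dien-1-one (racemic) | O=C1C(OC)=C(OC)C(O)=CC1C(OCC)OCC
F8 | step 2 | 2-(diethoxymethyl)-5,6-dimethoxybenzene-1,4-diol | CCOC(OCC)c1cc(O)c(OC)c(OC)c1O
F9 | step 2 | 2,5-dihydroxy-3,4-dimethoxybenzaldehyde | O=Cc1cc(O)c(OC)c(OC)c1O
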